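All runs stem from a simulated flask from invented constants; the scatter is artificial.

Two amounts and a winner are asked of the flasks epsilon and delta, and the earlier runs ash and maple have to answer.

| flask | substrate | partner | free catalyst | remark | time |
|---|---|---|---|---|---|
| ash | 0.98 M | 0.23 M | 20 mM | run made earlier |  |
| maple | 0.98 M | 0.73 M | 20 mM | run made earlier |  |
| epsilon | 0.98 M | 1.18 M | 20 mM |  | 40 min |
| delta | 0.98 M | 0.300 M | 20 mM |  | 80 min |

| run | time / min | target / % | substrate / % |
|---|---|---|---|
| ash | 4.00 | 0.8 | 99.5 |
| ash | 8.00 | 2.1 | 97.1 |
| ash | 12.0 | 3.9 | 96.7 |
| ash | 15.0 | 4.4 | 95.7 |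
| ash | 20.0 | 4.8 | 93.9 |
| maple | 4.00 | 2.0 | 97.5 |
| maple | 8.00 | 6.5 | 94.3 |
| maple | 12.0 | 9.5 | 89.6 |
| maple | 15.0 | 12.0 | 87.6 |
| maple | 20.0 | 14.8 | 84.7 |

(each reading ± 0.5 percentage points)

- the winner by amount of target, in percent of the substrate charged; "neither" if no more than 2 percentage points parts them (epsilon / delta / neither)
- how much target is there at the end, in percent of the substrate charged: epsilon
- how much target is there at the end, in percent of the substrate charged: delta



At the last reading, 20.0 min, I set the target formed, in molar terms, against each run's partner charge, supposing that each target takes one partner: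

ash 20.5%, maple 19.9%

The charges differ by a factor of 3.17, yet the shares match, which is how a pseudo-first-order loss of partner reads, so I need two times: the time asked, and the life of partner, the time constant of that loss at this catalyst charge, 90.3 min, taken from maple, whose last target reading is the larger. Their ratio gives the share of partner used, 1 − exp(−time/life):

epsilon: ratio 0.443, target 43.1%

delta: ratio 0.886, target 18.0%

My epsilon figure takes substrate well below maple's last 84.7%, untested ground, so I count it as a high side.

The forecast, reading “a reversible reaction”, gives 28% (21% to 36%) for epsilon and 10% (6.5% to 14%) for delta, with epsilon the winner; I name the same winner, with higher figures .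

Epsilon ends at 38.2% and delta at 18.7%, so epsilon wins, and both amounts stand above the forecast's ranges .

    partner + free catalyst → catalyst intermediate A (k = 0.795 L mol⁻¹ min⁻¹)
    substrate + catalyst intermediate A → catalyst intermediate B (k = 2.10 L mol⁻¹ min⁻¹)
    catalyst intermediate B → free catalyst + target (k = 11.7 min⁻¹)
    substrate + target → side product (k = 0.00313 L mol⁻¹ min⁻¹)

In delta, target still climbs from 12.4% at 40.0 min to 18.7% at 80.0 min, with 31% of the partner left; the life of partner gives that stretch a rise of 7 percentage points.

For delta read at 30 min, the life gives 8.65% target; the computed flask holds 10.0%.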